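**Plan**

1. Numbering used: O1, C2 (pentenynyl), C3 (Cl), C4 (CH2), C5 (Br), C6 (bromopentenyl). Retrosynthesis: both side chains go back to allyl groups (alkene cross-metathesis), C5–Br and C3–Cl to equatorial alcohols (SN2 with inversion), C6-allyl/C5-OH to a C5=C6 glycal epoxide, and the glycal to a 6-ethoxy acetal.
2. The ring is then cut at O1–C6 and C4–C5 in one oxa-[4+2] step. O1, C2, C3 and the unsubstituted methylene C4 are a latent 1-oxabutadiene (methyl 2-oxobut-3-enoate, whose ester carbon becomes the first CH2 of the enyne chain). C5–C6, with C6 bound to the ring oxygen, is a latent vinyl ether (ethyl vinyl ether).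
3. Forward: the cycloaddition closes the only ring first; then C2/C3 (hydroboration, chlorination), C5/C6 (glycal, epoxide, allyl Grignard), the bromopentenyl chain, the C2 allyl group, the C5 bromide and the enyne.
4. Stereochemistry: the Cu(OTf)2–bis(oxazoline) catalyst sets the acetal carbon C6; hydroboration anti to the ethoxy group relays it to C2 and C3; inversion gives the axial chloride, which steers the epoxidation; trans opening sets C6 and C5; a second inversion gives the axial bromide.

Key step: step 2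

Assumption: the sense of induction in step 2 follows the usual square-planar chelate model, on which the (R,R)-ligand gives the (S)-acetal 4; if the opposite sense were found, the (S,S)-ligand would be used with no other change.

**Step 1**
Reactants: 1 methyl 2-hydroxybut-3-enoate (racemic)
Product: 2 methyl 2-oxobut-3-enoate
Conditions: Dess–Martin periodinane (1.2 equiv), CH2Cl2, 0 °C → rt; silica plug; solution used at once
Reagents that add atoms: none
Why: Dess–Martin oxidation turns the secondary α-hydroxy ester into the vinyl α-keto ester under neutral conditions, and the stereocenter of 1 is erased, so racemic material suffices.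

**Step 2**
Reactants: 2 methyl 2-oxobut-3-enoate; 3 ethyl vinyl ether
Product: 4 methyl (2S)-2-ethoxy-3,4-dihydro-2H-pyran-6-carboxylate
Conditions: Cu(OTf)2 (5 mol %), (R,R)-2,2'-(propane-2,2-diyl)bis(4-tert-butyl-4,5-dihydro-1,3-oxazole) (5.5 mol %), 3 Å molecular sieves, THF, −40 → 0 °C; 3 (3 equiv); 2 added slowly
Reagents that add atoms: none
Why: The 1,2-dicarbonyl unit of 2 chelates divalent copper, which locks the s-cis 1-oxabutadiene (O1=C2–C3=C4) and lowers its LUMO, so that 3 adds in a concerted but asynchronous inverse-electron-demand [4+2] cycloaddition in which the C4–C5 bond (enone CH2 to vinyl ether CH2) runs ahead of the O1–C6 bond. The closest known reaction type is the hetero-Diels–Alder reaction of β,γ-unsaturated α-keto esters with enol ethers under Cu(OTf)2–bis(oxazoline) catalysis. The one ring, the dihydropyran, is closed in the cycloaddition mode (suprafacial [4π+2π]), not by a stepwise exo- or endo-trig cyclisation. The single new stereocenter, the acetal carbon C6, is controlled by the ligand: a tert-butyl group blocks one face of the chelated diene and the ethoxy group sits endo, which on the square-planar model should give the (S)-acetal with the (R,R)-ligand. The step needs regioselectivity (secured by the match of the nucleophilic CH2 of 3 with the electrophilic CH2 terminus of 2), endo and facial selectivity (both set by the catalyst) and chemoselectivity over self-dimerisation of 2 (secured by excess 3, low temperature and slow addition of 2).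

**Step 3**
Reactants: 4 methyl (2S)-2-ethoxy-3,4-dihydro-2H-pyran-6-carboxylate
Product: 5 [(2S)-2-ethoxy-3,4-dihydro-2H-pyran-6-yl]methanol
Conditions: diisobutylaluminium hydride (DIBAL-H, 2.5 equiv), CH2Cl2, −78 → 0 °C; aq. potassium sodium tartrate
Reagents that add atoms: none
Why: 1,2-Reduction of the conjugated ester to the primary allylic alcohol leaves acetal and enol ether untouched and makes the enol ether electron-rich for the hydroboration.

**Step 4**
Reactants: 5 [(2S)-2-ethoxy-3,4-dihydro-2H-pyran-6-yl]methanol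
Product: 6 tert-butyl{[(2S)-2-ethoxy-3,4-dihydro-2H-pyran-6-yl]methoxy}dimethylsilane
Conditions: tert-butyldimethylsilyl chloride (1.2 equiv), imidazole (2 equiv), DMF, 0 °C → rt
Reagents that add atoms: tert-butyldimethylsilyl chloride, CC(C)(C)[Si](C)(C)Cl
Why: Standard silylation keeps the primary oxygen out of the chlorination, the enol ether formation and the Grignard step.

**Step 5**
Reactants: 6 tert-butyl{[(2S)-2-ethoxy-3,4-dihydro-2H-pyran-6-yl]methoxy}dimethylsilane
Product: 7 (2S,3R,6S)-2-({[tert-butyl(dimethyl)silyl]oxy}methyl)-6-ethoxyoxan-3-ol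
Conditions: BH3·THF (1.5 equiv), THF, 0 °C; then aq. NaOH, H2O2, 0 °C → rt
Reagents that add atoms: hydrogen peroxide, OO
Why: Hydroboration–oxidation of the cyclic enol ether puts boron on C3 and hydrogen on C2 by syn addition to the face opposite the pseudo-axial anomeric ethoxy group, so C2 (side chain cis to OEt) and C3 (equatorial OH trans to the side chain) are set by relay from C6.

**Step 6**
Reactants: 7 (2S,3R,6S)-2-({[tert-butyl(dimethyl)silyl]oxy}methyl)-6-ethoxyoxan-3-ol
Product: 8 tert-butyl{[(2S,3S,6S)-3-chloro-6-ethoxyoxan-2-yl]methoxy}dimethylsilane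
Conditions: (n-Oct)3P (3 equiv), CCl4 (5 equiv), pyridine (1 equiv), toluene, 70 °C
Reagents that add atoms: tetrachloromethane, ClC(Cl)(Cl)Cl
Why: Appel-type chlorination, in which chloride displaces the C3 alkoxyphosphonium by SN2 with inversion, turns the equatorial alcohol into the axial chloride cis to the C2 side chain.

**Step 7**
Reactants: 8 tert-butyl{[(2S,3S,6S)-3-chloro-6-ethoxyoxan-2-yl]methoxy}dimethylsilane
Product: 9 tert-butyl{[(2S,3S)-3-chloro-3,4-dihydro-2H-pyran-2-yl]methoxy}dimethylsilane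
Conditions: Me3SiOTf (1.5 equiv), i-Pr2NEt (3 equiv), CH2Cl2, −20 °C → rt
Reagents that add atoms: none
Why: Acetal-to-enol-ether elimination (silyl triflate ionises the acetal, the hindered amine removes a C5 proton) gives the C5=C6 glycal; C6 can be flattened because its information now resides in C2 and C3.

**Step 8**
Reactants: 9 tert-butyl{[(2S,3S)-3-chloro-3,4-dihydro-2H-pyran-2-yl]methoxy}dimethylsilane
Product: 11 (2R,3S,5S,6S)-6-({[tert-butyl(dimethyl)silyl]oxy}methyl)-5-chloro-2-(prop-2-en-1-yl)oxan-3-ol, via glycal epoxide 10 (not isolated)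
Conditions: dimethyldioxirane (acetone solution, 1.2 equiv), CH2Cl2, −78 → 0 °C; volatiles removed; then allylmagnesium chloride (3 equiv), THF, −78 → 0 °C; aq. NH4Cl
Reagents that add atoms: dimethyldioxirane, CC1(C)OO1; allylmagnesium chloride, C=CC[Mg]Cl
Why: Dimethyldioxirane should epoxidise the enol ether on the face opposite the pseudo-axial C3 chlorine, and the allyl Grignard reagent opens the 1,2-anhydro acetal at C6 with inversion (known trans opening of glycal epoxides), which places the C6 allyl group cis to the C2 side chain and the equatorial C5 alcohol trans to it.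

**Step 9**
Reactants: 12 2-bromobut-1-ene
Product: 14 2-(but-1-en-2-yl)-4,4,5,5-tetramethyl-1,3,2-dioxaborolane, via alkenylmagnesium bromide 13 (not isolated)
Conditions: Mg turnings, I2 (cat.), THF, rt → 40 °C; then 2-isopropoxy-4,4,5,5-tetramethyl-1,3,2-dioxaborolane, −78 °C → rt; aq. NH4Cl
Reagents that add atoms: 2-isopropoxy-4,4,5,5-tetramethyl-1,3,2-dioxaborolane, CC(C)OB1OC(C)(C)C(C)(C)O1
Why: Magnesium insertion into the alkenyl bromide and borylation of the Grignard reagent is the standard route to an alkenyl pinacol boronate.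

**Step 10**
Reactants: 11 (2R,3S,5S,6S)-6-({[tert-butyl(dimethyl)silyl]oxy}methyl)-5-chloro-2-(prop-2-en-1-yl)oxan-3-ol; 14 2-(but-1-en-2-yl)-4,4,5,5-tetramethyl-1,3,2-dioxaborolane
Product: 15 (2R,3S,5S,6S)-6-({[tert-butyl(dimethyl)silyl]oxy}methyl)-5-chloro-2-[(2Z)-3-(4,4,5,5-tetramethyl-1,3,2-dioxaborolan-2-yl)pent-2-en-1-yl]oxan-3-ol
Conditions: second-generation Hoveyda–Grubbs catalyst (10 mol %), 14 (3 equiv), CH2Cl2, 40 °C
Reagents that add atoms: none
Why: Alkene cross-metathesis of a terminal alkene with a 1,1-disubstituted alkenyl pinacol boronate is a known route to trisubstituted alkenyl boronates, and the preferred isomer should carry the boryl group trans to the new chain (ethyl cis), the geometry needed.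

**Step 11**
Reactants: 15 (2R,3S,5S,6S)-6-({[tert-butyl(dimethyl)silyl]oxy}methyl)-5-chloro-2-[(2Z)-3-(4,4,5,5-tetramethyl-1,3,2-dioxaborolan-2-yl)pent-2-en-1-yl]oxan-3-ol
Product: 17 (2R,3S,5S,6S)-2-[(2E)-3-bromopent-2-en-1-yl]-5-chloro-6-(hydroxymethyl)oxan-3-ol, via silyl ether 16 (not isolated)
Conditions: CuBr2 (3 equiv), MeOH/H2O (1:1), 70 °C; then aq. HCl (1 M) added, rt
Reagents that add atoms: copper dibromide, [Cu+2].[Br-].[Br-]
Why: Copper-mediated bromodeboronation runs through boron-to-copper transmetalation and C–Br reductive elimination at the same carbon, so bromine takes the place of boron with retention (E-bromoalkene), and dilute acid then cleaves the primary silyl ether.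

**Step 12**
Reactants: 17 (2R,3S,5S,6S)-2-[(2E)-3-bromopent-2-en-1-yl]-5-chloro-6-(hydroxymethyl)oxan-3-ol
Product: 19 (2R,3S,5S,6S)-2-[(2E)-3-bromopent-2-en-1-yl]-5-chloro-6-(prop-2-en-1-yl)oxan-3-ol, via primary triflate 18 (not isolated)
Conditions: Tf2O (1.05 equiv), 2,6-lutidine (1.5 equiv), CH2Cl2, −78 °C; cold aqueous work-up; crude triflate, vinylmagnesium bromide (4 equiv), CuI (20 mol %), THF, −78 → −20 °C
Reagents that add atoms: vinylmagnesium bromide, C=C[Mg]Br
Why: The primary hydroxyl is triflated selectively at low temperature and the triflate is displaced in a CuI-catalysed Grignard coupling (SN2 at the primary carbon), which makes the former ester carbon the CH2 of an allyl group without touching a stereocenter.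

**Step 13**
Reactants: 19 (2R,3S,5S,6S)-2-[(2E)-3-bromopent-2-en-1-yl]-5-chloro-6-(prop-2-en-1-yl)oxan-3-ol
Product: 20 (2R,3R,5S,6S)-3-bromo-2-[(2E)-3-bromopent-2-en-1-yl]-5-chloro-6-(prop-2-en-1-yl)oxane
Conditions: CBr4 (3 equiv), (n-Oct)3P (6 equiv), toluene, 70 °C
Reagents that add atoms: tetrabromomethane, BrC(Br)(Br)Br
Why: Appel-type bromination, in which bromide displaces the equatorial C5 alkoxyphosphonium by SN2 with inversion, should give the axial bromide cis to the other three substituents.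

**Step 14**
Reactants: 21 ethynyltri(propan-2-yl)silane; 22 bromoethene
Product: 23 (but-3-en-1-yn-1-yl)tri(propan-2-yl)silane
Conditions: Pd(PPh3)2Cl2 (2 mol %), CuI (4 mol %), i-Pr2NH, THF, 0 °C → rt
Reagents that add atoms: none
Why: Sonogashira coupling of the terminal alkyne with vinyl bromide gives the silyl-capped conjugated enyne needed as metathesis partner.

**Step 15**
Reactants: 20 (2R,3R,5S,6S)-3-bromo-2-[(2E)-3-bromopent-2-en-1-yl]-5-chloro-6-(prop-2-en-1-yl)oxane; 23 (but-3-en-1-yn-1-yl)tri(propan-2-yl)silane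
Product: 24 {(3Z)-5-[(2S,3S,5R,6R)-5-bromo-6-[(2E)-3-bromopent-2-en-1-yl]-3-chlorooxan-2-yl]pent-3-en-1-yn-1-yl}tri(propan-2-yl)silane
Conditions: second-generation Grubbs catalyst (10 mol %), 23 (5 equiv), benzene, 60 °C
Reagents that add atoms: none
Why: Cross-metathesis of a terminal alkene with a silyl-capped conjugated enyne is known to favour the (Z)-enyne, the bulky silyl group should keep the alkyne out of enyne metathesis, and the trisubstituted bromoalkene is inert.

**Step 16**
Reactants: 24 {(3Z)-5-[(2S,3S,5R,6R)-5-bromo-6-[(2E)-3-bromopent-2-en-1-yl]-3-chlorooxan-2-yl]pent-3-en-1-yn-1-yl}tri(propan-2-yl)silane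
Product: 25 (2R,3R,5S,6S)-3-bromo-2-[(2E)-3-bromopent-2-en-1-yl]-5-chloro-6-[(2Z)-pent-2-en-4-yn-1-yl]oxane
Conditions: tetrabutylammonium fluoride (1.2 equiv), AcOH (1.2 equiv), THF, 0 °C
Reagents that add atoms: none
Why: Fluoride removes the triisopropylsilyl group from the alkyne, and buffering with acetic acid at low temperature should keep the secondary axial halides from E2 elimination.

**Compound list**

1 | methyl 2-hydroxybut-3-enoate (racemic) | C=CC(O)C(=O)OC | starting material
2 | methyl 2-oxobut-3-enoate | C=CC(=O)C(=O)OC | intermediate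
3 | ethyl vinyl ether | C=COCC | starting material
4 | methyl (2S)-2-ethoxy-3,4-dihydro-2H-pyran-6-carboxylate | COC(=O)C1=CCC[C@@H](OCC)O1 | intermediate
5 | [(2S)-2-ethoxy-3,4-dihydro-2H-pyran-6-yl]methanol | OCC1=CCC[C@@H](OCC)O1 | intermediate
6 | tert-butyl{[(2S)-2-ethoxy-3,4-dihydro-2H-pyran-6-yl]methoxy}dimethylsilane | CC(C)(C)[Si](C)(C)OCC1=CCC[C@@H](OCC)O1 | intermediate
7 | (2S,3R,6S)-2-({[tert-butyl(dimethyl)silyl]oxy}methyl)-6-ethoxyoxan-3-ol | CC(C)(C)[Si](C)(C)OC[C@H]1[C@H](O)CC[C@@H](OCC)O1 | intermediate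
8 | tert-butyl{[(2S,3S,6S)-3-chloro-6-ethoxyoxan-2-yl]methoxy}dimethylsilane | CC(C)(C)[Si](C)(C)OC[C@H]1[C@@H](Cl)CC[C@@H](OCC)O1 | intermediate
9 | tert-butyl{[(2S,3S)-3-chloro-3,4-dihydro-2H-pyran-2-yl]methoxy}dimethylsilane | CC(C)(C)[Si](C)(C)OC[C@H]1[C@@H](Cl)CC=CO1 | intermediate
10 | tert-butyl{[(1R,3S,4S,6S)-4-chloro-2,7-dioxabicyclo[4.1.0]heptan-3-yl]methoxy}dimethylsilane | CC(C)(C)[Si](C)(C)OC[C@H]1[C@@H](Cl)C[C@@H]2O[C@@H]2O1 | intermediate
11 | (2R,3S,5S,6S)-6-({[tert-butyl(dimethyl)silyl]oxy}methyl)-5-chloro-2-(prop-2-en-1-yl)oxan-3-ol | CC(C)(C)[Si](C)(C)OC[C@H]1[C@@H](Cl)C[C@H](O)[C@@H](CC=C)O1 | intermediate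
12 | 2-bromobut-1-ene | C=C(Br)CC | starting material
13 | (but-1-en-2-yl)magnesium bromide | C=C(CC)[Mg]Br | intermediate
14 | 2-(but-1-en-2-yl)-4,4,5,5-tetramethyl-1,3,2-dioxaborolane | C=C(CC)B1OC(C)(C)C(C)(C)O1 | intermediate
15 | (2R,3S,5S,6S)-6-({[tert-butyl(dimethyl)silyl]oxy}methyl)-5-chloro-2-[(2Z)-3-(4,4,5,5-tetramethyl-1,3,2-dioxaborolan-2-yl)pent-2-en-1-yl]oxan-3-ol | CC(C)(C)[Si](C)(C)OC[C@H]1[C@@H](Cl)C[C@H](O)[C@@H](C/C=C(/B2OC(C)(C)C(C)(C)O2)CC)O1 | intermediate
16 | (2R,3S,5S,6S)-2-[(2E)-3-bromopent-2-en-1-yl]-6-({[tert-butyl(dimethyl)silyl]oxy}methyl)-5-chlorooxan-3-ol | CC(C)(C)[Si](C)(C)OC[C@H]1[C@@H](Cl)C[C@H](O)[C@@H](C/C=C(/Br)CC)O1 | intermediate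
17 | (2R,3S,5S,6S)-2-[(2E)-3-bromopent-2-en-1-yl]-5-chloro-6-(hydroxymethyl)oxan-3-ol | OC[C@H]1[C@@H](Cl)C[C@H](O)[C@@H](C/C=C(/Br)CC)O1 | intermediate
18 | [(2S,3S,5S,6R)-6-[(2E)-3-bromopent-2-en-1-yl]-3-chloro-5-hydroxyoxan-2-yl]methyl trifluoromethanesulfonate | FC(F)(F)S(=O)(=O)OC[C@H]1[C@@H](Cl)C[C@H](O)[C@@H](C/C=C(/Br)CC)O1 | intermediate
19 | (2R,3S,5S,6S)-2-[(2E)-3-bromopent-2-en-1-yl]-5-chloro-6-(prop-2-en-1-yl)oxan-3-ol | C=CC[C@H]1[C@@H](Cl)C[C@H](O)[C@@H](C/C=C(/Br)CC)O1 | intermediate
20 | (2R,3R,5S,6S)-3-bromo-2-[(2E)-3-bromopent-2-en-1-yl]-5-chloro-6-(prop-2-en-1-yl)oxane | C=CC[C@H]1[C@@H](Cl)C[C@@H](Br)[C@@H](C/C=C(/Br)CC)O1 | intermediate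
21 | ethynyltri(propan-2-yl)silane | C#C[Si](C(C)C)(C(C)C)C(C)C | starting material
22 | bromoethene | C=CBr | starting material
23 | (but-3-en-1-yn-1-yl)tri(propan-2-yl)silane | C=CC#C[Si](C(C)C)(C(C)C)C(C)C | intermediate
24 | {(3Z)-5-[(2S,3S,5R,6R)-5-bromo-6-[(2E)-3-bromopent-2-en-1-yl]-3-chlorooxan-2-yl]pent-3-en-1-yn-1-yl}tri(propan-2-yl)silane | CC(C)[Si](C(C)C)(C(C)C)C#C/C=C\C[C@H]1[C@@H](Cl)C[C@@H](Br)[C@@H](C/C=C(/Br)CC)O1 | intermediate
25 | (2R,3R,5S,6S)-3-bromo-2-[(2E)-3-bromopent-2-en-1-yl]-5-chloro-6-[(2Z)-pent-2-en-4-yn-1-yl]oxane | C#C/C=C\C[C@@H]1O[C@H](C/C=C(/Br)CC)[C@H](Br)C[C@@H]1Cl | target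

**Step count**

Total: 16 steps. Longest linear sequence: 14 steps (steps 1–8, 10–13, 15, 16).

**Steps most likely to fail**

Step 13 (C5 bromination). The bromide must enter C5 on the face that already carries the axial C3 chlorine. Backside attack on the alkoxyphosphonium is therefore slow, and at 70 °C E2 loss toward C4 or participation of the ring oxygen (oxiranium formation, then retention or ring contraction) may take over. The fallback uncouples activation from substitution. It sets out from 19, which is converted with chloromethanesulfonyl chloride and pyridine (CH2Cl2, 0 °C) into the isolable (2R,3S,5S,6S)-2-[(2E)-3-bromopent-2-en-1-yl]-5-chloro-6-(prop-2-en-1-yl)oxan-3-yl chloromethanesulfonate F1. This much better leaving group is then displaced with inversion by excess LiBr in THF near room temperature, and the route is rejoined at 20.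

Step 10 (cross-metathesis to the alkenyl boronate). The hindered 1,1-disubstituted boronate may react too slowly to form the trisubstituted alkene, the allyl group may homodimerise, and the double-bond geometry may not be fully controlled. The fallback builds the bromoalkene from a silylalkyne without metathesis and sets out from 11.

- Lemieux–Johnson cleavage of the allyl group (OsO4 cat., NaIO4, 2,6-lutidine, dioxane/H2O) gives 2-[(2R,3S,5S,6S)-6-({[tert-butyl(dimethyl)silyl]oxy}methyl)-5-chloro-3-hydroxyoxan-2-yl]acetaldehyde F2, which may rest as its lactol.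
- Seyferth–Gilbert homologation with the Ohira–Bestmann reagent (K2CO3, MeOH) gives (2R,3S,5S,6S)-6-({[tert-butyl(dimethyl)silyl]oxy}methyl)-5-chloro-2-(prop-2-yn-1-yl)oxan-3-ol F3.
- n-BuLi (2 equiv), then Me3SiCl and a mildly acidic work-up that frees the O-silyl group, gives (2R,3S,5S,6S)-6-({[tert-butyl(dimethyl)silyl]oxy}methyl)-5-chloro-2-[3-(trimethylsilyl)prop-2-yn-1-yl]oxan-3-ol F4.
- syn-Hydroalumination with DIBAL-H in the presence of a donor amine places aluminium on the silyl-bearing carbon cis to the new hydrogen; MeLi then EtI ethylates that position with retention and gives (2R,3S,5S,6S)-6-({[tert-butyl(dimethyl)silyl]oxy}methyl)-5-chloro-2-[(2Z)-3-(trimethylsilyl)pent-2-en-1-yl]oxan-3-ol F5.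
- Bromodesilylation (Br2, CH2Cl2, −78 °C, then NaOMe; anti addition and anti elimination, net inversion) gives the (E)-bromoalkene, and the route is rejoined at 16.

Step 15 (enyne cross-metathesis). Secondary metathesis may erode the Z geometry, and the catalyst may be diverted by the alkyne. The fallback replaces metathesis by a carbonyl olefination and sets out from 20. Chemoselective Lemieux–Johnson cleavage of the terminal alkene (OsO4 cat., NaIO4, 2,6-lutidine; the bromoalkene is electron-poor and trisubstituted) gives 2-[(2S,3S,5R,6R)-5-bromo-6-[(2E)-3-bromopent-2-en-1-yl]-3-chlorooxan-2-yl]acetaldehyde F6. Z-selective Peterson olefination with lithiated 1,3-bis(triisopropylsilyl)propyne (n-BuLi, THF, −78 °C) then rejoins the route at 24.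

**Further compounds**

F1 | step 13 | (2R,3S,5S,6S)-2-[(2E)-3-bromopent-2-en-1-yl]-5-chloro-6-(prop-2-en-1-yl)oxan-3-yl chloromethanesulfonate | C=CC[C@H]1[C@@H](Cl)C[C@H](OS(=O)(=O)CCl)[C@@H](C/C=C(/Br)CC)O1
F2 | step 10 | 2-[(2R,3S,5S,6S)-6-({[tert-butyl(dimethyl)silyl]oxy}methyl)-5-chloro-3-hydroxyoxan-2-yl]acetaldehyde | CC(C)(C)[Si](C)(C)OC[C@H]1[C@@H](Cl)C[C@H](O)[C@@H](CC=O)O1
F3 | step 10 | (2R,3S,5S,6S)-6-({[tert-butyl(dimethyl)silyl]oxy}methyl)-5-chloro-2-(prop-2-yn-1-yl)oxan-3-ol | CC(C)(C)[Si](C)(C)OC[C@H]1[C@@H](Cl)C[C@H](O)[C@@H](CC#C)O1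
F4 | step 10 | (2R,3S,5S,6S)-6-({[tert-butyl(dimethyl)silyl]oxy}methyl)-5-chloro-2-[3-(trimethylsilyl)prop-2-yn-1-yl]oxan-3-ol | CC(C)(C)[Si](C)(C)OC[C@H]1[C@@H](Cl)C[C@H](O)[C@@H](CC#C[Si](C)(C)C)O1
F5 | step 10 | (2R,3S,5S,6S)-6-({[tert-butyl(dimethyl)silyl]oxy}methyl)-5-chloro-2-[(2Z)-3-(trimethylsilyl)pent-2-en-1-yl]oxan-3-ol | CC(C)(C)[Si](C)(C)OC[C@H]1[C@@H](Cl)C[C@H](O)[C@@H](C/C=C(\[Si](C)(C)C)CC)O1
F6 | step 15 | 2-[(2S,3S,5R,6R)-5-bromo-6-[(2E)-3-bromopent-2-en-1-yl]-3-chlorooxan-2-yl]acetaldehyde | O=CC[C@H]1[C@@H](Cl)C[C@@H](Br)[C@@H](C/C=C(/Br)CC)O1
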